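The vessel is a closed, stirred slurry: electrophile and nucleophile in solution, solid base undissolved at the start.

electrophile 0.33 M; solid base 3.00 equiv; time 3.0 h

1. the equivalents of nucleophile at which the part of the electrophile that has reacted at 3.0 h is just 90%

    nucleophile + acid set free ⇌ protonated nucleophile, settled at all times (K1 = 930 L mol⁻¹)
    electrophile + nucleophile → acid set free + product (k2 = 0.027 L mol⁻¹ min⁻¹)
    acid set free + free base ⇌ salt of the base, settled at all times (K3 = 42000 L mol⁻¹)
    solid base ⇌ free base, rate k4*(cs4 - [free base]) while solid is left; crystals form when [free base] > cs4 (cs4 = 0.19 M, k4 = 0.0065 min⁻¹)

My reckoning starts from one mean. The coupling reaches the asked conversion if the free nucleophile averages 1.44 equiv of the electrophile charge: the free-nucleophile demand, ln(1/(1 − conversion)) divided by k2, the run time and the electrophile concentration. The charge must cover this demand plus what the run takes away.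

In the first instants, a proton of acid set free finds no dissolved free base and so lands on nucleophile. Each electrophile reacted then costs two nucleophiles. At the pace the demand implies, acid appears at 0.768 h⁻¹ of the charge, faster than the dissolving ceiling of 0.225 h⁻¹.

In the middle, on this reckoning, release falls below that ceiling once a fraction 0.293 of the electrophile remains. At the fork a proton favours dissolved free base, since the constants stand 45.2 to one, so from about then protonated nucleophile gives nucleophile back.

By the end, at most 0.674 equiv has dissolved, less than the 0.900 equiv of acid set free, so at least 0.226 equiv stays as protonated nucleophile. Taking free nucleophile as steady, the mean reacted fraction is 0.609, which costs 1.22 equiv of nucleophile, while dissolved base returns 0.337 equiv on average. I therefore commit to 2.32 equiv.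

The forecast stands higher, at 2.45 equiv, and says: “Reaching 90 % needs an average free nucleophile of about 0.47 M over the run”. The simulated flask needs 2.44 equiv.

At 3.00 h in this flask, the coupling gives the electrophile a half-life of 1.1 h, while the nucleophile's is 13 h, long against the run, and the electrophile's figure reads back as 1.23 equiv of free nucleophile at that moment, below the mean demand. In the second flask, with a fifth less nucleophile, 1.95 equiv, the electrophile reacted reaches 82.8%, and the demand for that conversion is 1.10 equiv of free nucleophile.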